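All runs are simulated for an exercise; noise was put on by code.

A reagent cannot react before it is in the flask, so I counted how many hours of full charge each slow feed really gives.

* the flask with the highest amount of side product, in percent of the substrate charged ("all alike" if they lie within 1.5 percentage points) (Wednesday's / Sunday's / Friday's / all alike)
* final side product, as a percentage of the substrate charged, in Wednesday's
* final side product, as a percentage of the substrate charged, in Sunday's
* final side product, as a percentage of the substrate charged, in Friday's

| setting | delta | alpha | zeta | Wednesday's | Sunday's | Friday's |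
|---|---|---|---|---|---|---|
| substrate | 32 mM | 32 mM | 32 mM | 32 mM (fed, over 30 h) | 32 mM | 32 mM |
| partner | 32 mM | 16 mM | 24 mM | 32.0 mM | 32.0 mM | 32.0 mM |
| rival reagent | 32 mM | 32 mM | 32 mM | 32.0 mM | 32.0 mM | 32.0 mM (fed, over 30 h) |
| protic impurity | 6.4 mM | 6.4 mM | 6.4 mM | 6.40 mM | 6.40 mM | 6.40 mM |
| remark | run made earlier | run made earlier | run made earlier | all else is in the flask from the start; the feed brings no volume worth counting | everything together at the start | all else is in the flask from the start; the feed brings no volume worth counting |
| time |  |  |  | 40 h | 40 h | 40 h |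

| run | time / h | side product / % | target / % |
|---|---|---|---|
| delta | 6.00 | 9.6 | 5.9 |
| delta | 12.0 | 17.1 | 7.1 |
| delta | 15.0 | 19.4 | 7.2 |
| delta | 25.0 | 28.4 | 8.8 |
| delta | 30.0 | 31.6 | 9.4 |
| delta | 40.0 | 37.5 | 9.3 |
| alpha | 4.00 | 6.1 | 2.2 |
| alpha | 6.00 | 9.6 | 2.7 |
| alpha | 8.00 | 12.6 | 3.3 |
| alpha | 15.0 | 20.3 | 4.2 |
| alpha | 20.0 | 25.2 | 4.5 |
| alpha | 30.0 | 33.4 | 5.3 |
| alpha | 50.0 | 44.8 | 4.9 |
| zeta | 2.50 | 4.1 | 1.6 |
| zeta | 8.00 | 11.4 | 5.6 |
| zeta | 15.0 | 20.0 | 5.9 |
| zeta | 20.0 | 24.6 | 6.5 |
| zeta | 30.0 | 33.4 | 7.2 |
| zeta | 40.0 | 38.3 | 8.2 |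
| zeta | 50.0 | 44.4 | 7.0 |

(each reading ± 0.5 percentage points)

- the earlier runs were read with a standard deviation of 0.5 percentage points
- a reading or a percentage of target counts all its forms, free or not

At 15.0 h, side product read 19.4%, 20.0% and 20.3% with partner at 32 mM, 24 mM and 16 mM, so I set partner aside. I took side product as substrate meeting rival reagent. That was an assumption, as the runs held both at equal charge. For such a second-order step at equal charges, with nothing else using either, the share made over the share unmade grows in proportion to time, and its slope is rate constant times charge. The delta run, whose recipe Sunday's repeats, gave me that slope as an average over the run: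

> made ÷ unmade = 37.5% ÷ 62.5% = 0.600
> per hour: 0.600 ÷ 40.0 h = 0.0150 h⁻¹

So I expected about 37.5% in Sunday's. In a steady feed, the amount fed so far climbs from nothing to the charge, averaging half of it, so as an estimate I counted each feed hour as half and each later hour as whole:

> full-charge hours = 40 h less half of 30 h = 25.0 h
> count = 0.0150 h⁻¹ × 25.0 h = 0.375
> side product = count ÷ (count + one) = 27.3%

This turnover count, the rate per hour times the full-charge hours, gave me one figure for both fed flasks, Wednesday's and Friday's.

The forecast named Sunday's, with 38% (36.5% to 39.5%) there. It gave 28.5% (25% to 32%) for Wednesday's and 27.5% (23% to 32%) for Friday's, two figures where I had one. Its ground was “Feeding either partner of a bimolecular step”.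

The flasks gave 28.8% in Wednesday's, 38.2% in Sunday's and 27.2% in Friday's, so Sunday's led, as forecast. My figure of 27.3%, from the count of 0.375, stood 1.5 percentage points below Wednesday's.

    substrate + partner → target (k = 0.00630 M⁻¹ min⁻¹)
    substrate + rival reagent → side product (k = 0.00900 M⁻¹ min⁻¹)
    partner + target ⇌ idle adduct, settled at all times (K = 75.0 M⁻¹)
    partner + protic impurity → quenched reagent (k = 0.0150 M⁻¹ min⁻¹)
    partner → decomposed reagent (k = 0.00140 min⁻¹)

In Friday's at 40.0 h, partner's half-life by decomposition was 8.3 h, shorter than substrate's 55 h by the side step. Partner stood at 2.6% of its charge and substrate at 62%.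

A neighbour of Friday's fed 8.0 mM of rival reagent, so substrate outnumbered it 4.00 to one. Holding substrate at its charge makes the loss of rival reagent pseudo-first-order with the same count:

> rival reagent turned = one minus exp(−0.375) = 31.3%
> side product = 31.3% × 8.0 mM ÷ 32 mM = 7.83%

The neighbour gave 7.61%.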